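The route rests on cutting ring A of unit 1 (the 7-methoxyflavonol) away from the 3-oxygenated 4-pyranone that is its ring C. This ring A is a resorcinol carrying C5–OH, C6–H, C7–OMe and C8–H and fused through C4a and C8a, which is the pattern a vinylketene and an ynol ether deliver. One operation (Wolff rearrangement, [2+2] addition of methoxyacetylene, 4π opening, 6π closure) should therefore form C5–C6, C7–C8 and C4a–C5 and set the 5-OH/7-OMe difference without any protecting group on that ring. The precursor is a 2-diazoacetyl-5-benzyloxy-6-aryl-4-pyranone whose aryl group already holds ring B of unit 1, the diaryl ether and the tribenzylated 5,7-dihydroxyflavonol (unit 2).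

Key step: step 12

Abbreviation used in names: Ar = 3-(benzyloxy)-4-{2-methoxy-4-[3,5,7-tris(benzyloxy)-4-oxo-4H-chromen-2-yl]phenoxy}phenyl (ring B of unit 1 with its diaryl ether and benzylated unit 2).

Assumption: acetophenone 4 is taken as purchasable, like bromophenol 1 and aldehyde 2; the target has no stereocentre, so transient sp3 intermediates are racemic.

Step 1
Reactants: 1 2-(benzyloxy)-4-bromophenol; 2 4-fluoro-3-methoxybenzaldehyde
Product: 3 4-[2-(benzyloxy)-4-bromophenoxy]-3-methoxybenzaldehyde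
Conditions: K2CO3, DMF, 110 °C
Reagents that add atoms: none
Why: SNAr reaction in which the phenoxide of 1 displaces the fluoride para to the formyl group, which stabilises the Meisenheimer intermediate, while the aryl bromide is inert.

Step 2
Reactants: 3 4-[2-(benzyloxy)-4-bromophenoxy]-3-methoxybenzaldehyde; 4 1-[2,4-bis(benzyloxy)-6-hydroxyphenyl]ethanone
Product: 5 (E)-1-[2,4-bis(benzyloxy)-6-hydroxyphenyl]-3-{4-[2-(benzyloxy)-4-bromophenoxy]-3-methoxyphenyl}prop-2-en-1-one
Conditions: KOH, EtOH/THF, 20 °C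
Reagents that add atoms: none
Why: Claisen–Schmidt condensation of the ketone enolate with the non-enolisable aldehyde, followed by base-induced loss of water from the aldol, should give the conjugated (E)-chalcone with the hydrogen-bonded 2'-OH left free.

Step 3
Reactants: 5 (E)-chalcone from step 2
Product: 7 5,7-bis(benzyloxy)-2-{4-[2-(benzyloxy)-4-bromophenoxy]-3-methoxyphenyl}-3-hydroxy-4H-chromen-4-one, via trans-dihydroflavonol 6 (not isolated)
Conditions: 30% aq. H2O2, NaOH, MeOH/THF, 0 °C to 20 °C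
Reagents that add atoms: hydrogen peroxide, OO
Why: Algar–Flynn–Oyamada reaction, in which alkaline peroxide oxidises the 2'-hydroxychalcone with 6-endo closure to the dihydroflavonol and dehydrogenates it in the same pot to the flavonol, the aryl bromide and benzyl ethers being inert.

Step 4
Reactants: 7 flavonol from step 3
Product: 8 3,5,7-tris(benzyloxy)-2-{4-[2-(benzyloxy)-4-bromophenoxy]-3-methoxyphenyl}-4H-chromen-4-one
Conditions: BnBr, K2CO3, DMF, 50 °C
Reagents that add atoms: benzyl bromide, BrCc1ccccc1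
Why: Williamson etherification of the acidic 3-OH, the only free hydroxyl, so that it cannot be methylated or acylated in step 10.

Step 5
Reactants: 8 tribenzylated flavonol bromide from step 4
Product: 9 3,5,7-tris(benzyloxy)-2-{4-[2-(benzyloxy)-4-(4,4,5,5-tetramethyl-1,3,2-dioxaborolan-2-yl)phenoxy]-3-methoxyphenyl}-4H-chromen-4-one
Conditions: B2pin2, PdCl2(dppf), KOAc, 1,4-dioxane, 90 °C
Reagents that add atoms: bis(pinacolato)diboron, CC1(C)OB(OC1(C)C)B1OC(C)(C)C(C)(C)O1
Why: Miyaura borylation of the aryl bromide, with acetate too weak a base to start biaryl coupling and the chromone and ethers as spectators.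

Step 6
Reactants: 10 kojic acid (5-hydroxy-2-(hydroxymethyl)-4H-pyran-4-one)
Product: 11 6-bromo-5-hydroxy-2-(hydroxymethyl)-4H-pyran-4-one
Conditions: NBS, MeCN/H2O, 0 °C
Reagents that add atoms: N-bromosuccinimide, O=C1CCC(=O)N1Br
Why: Electrophilic bromination of the enol-like C5–OH/C6–H unit, C6 (ortho to the free hydroxyl) being the established site of halogenation of kojic acid.

Step 7
Reactants: 11 6-bromokojic acid from step 6
Product: 12 5-(benzyloxy)-6-bromo-2-(hydroxymethyl)-4H-pyran-4-one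
Conditions: BnBr, K2CO3, DMF, 20 °C
Reagents that add atoms: benzyl bromide, BrCc1ccccc1
Why: Williamson etherification in which carbonate deprotonates only the enolic 5-OH, which is far more acidic than the primary alcohol.

Step 8
Reactants: 12 5-(benzyloxy)-6-bromo-2-(hydroxymethyl)-4H-pyran-4-one
Product: 13 5-(benzyloxy)-6-bromo-4-oxo-4H-pyran-2-carboxylic acid
Conditions: CrO3, aq. H2SO4, acetone, 0 °C
Reagents that add atoms: water, O
Why: Jones oxidation of the primary alcohol through the aldehyde hydrate (the aqueous acid supplies the second carboxyl oxygen), a standard conversion for 5-O-benzylkojic acid, which the benzyl ether and the vinylic bromide should tolerate in cold acid.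

Step 9
Reactants: 9 pinacol boronate from step 5; 13 5-(benzyloxy)-6-bromo-4-oxo-4H-pyran-2-carboxylic acid
Product: 14 5-(benzyloxy)-6-Ar-4-oxo-4H-pyran-2-carboxylic acid
Conditions: PdCl2(dppf) (5 mol %), K3PO4, 1,4-dioxane/H2O, 80 °C; then aq. HCl
Reagents that add atoms: none
Why: Suzuki–Miyaura coupling in which the C6–Br bond, a vinylogous acyl bromide, should add quickly to palladium, the substrate reacting as its carboxylate, which also makes the pyranone less prone to attack by hydroxide.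

Step 10
Reactants: 14 5-(benzyloxy)-6-Ar-4-oxo-4H-pyran-2-carboxylic acid
Product: 16 2-diazoacetyl-5-(benzyloxy)-6-Ar-4H-pyran-4-one, via acid chloride 15 (not isolated)
Conditions: (COCl)2 (1.1 equiv), cat. DMF, CH2Cl2, 0 °C; evaporate; CH2N2 (3 equiv), Et2O/THF, 0 °C
Reagents that add atoms: diazomethane, C=[N+]=[N-]
Why: Acid chloride formation under Vilsmeier-type catalysis followed by Arndt–Eistert-type acylation of diazomethane, a second equivalent of which consumes the HCl, as is known for chromone-2-carbonyl chlorides.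

Step 11
Reactants: 17 chloroacetaldehyde dimethyl acetal
Product: 19 methoxyacetylene, via sodium methoxyacetylide 18 (not isolated)
Conditions: NaNH2 (3 equiv), liq. NH3, −33 °C; then sat. aq. NaCl, −20 °C, distil into a −78 °C trap
Reagents that add atoms: none
Why: Twofold base-induced elimination (methanol, then HCl), the standard preparation of alkoxyacetylenes; the third equivalent of amide holds the product as its acetylide until the cold aqueous quench, and the volatile alkyne is used at once as a cold solution.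

Step 12
Reactants: 16 2-diazoacetyl-5-(benzyloxy)-6-Ar-4H-pyran-4-one; 19 methoxyacetylene
Product: 24 3-(benzyloxy)-5-hydroxy-7-methoxy-2-Ar-4H-chromen-4-one, via pyranonylketene 20 (not isolated), via methoxycyclobutenone 21 (not isolated), via dienylketene 22 (not isolated), via dienone tautomer 23 (not isolated)
Conditions: 19 (5 equiv), 450 nm LEDs, ClCH2CH2Cl, 10 °C, sealed tube; then 80 °C in the dark
Reagents that add atoms: none
Why: Proposed new method: 450 nm light, absorbed by the diazo ketone but not by the 3-benzyloxypyranone and 3-benzyloxychromone units (which photocyclise under UV), expels N2 and the pyranonyl group shifts to the former diazo carbon (Wolff rearrangement) to give ketene 20; the nucleophilic CH carbon of the ynol ether attacks the ketene carbonyl carbon and [2+2] closure gives 3-methoxycyclobutenone 21 (C5–C6 and C7–C8 made). At 80 °C reversible conrotatory 4π opening of 21 gives dienylketene 22, whose isomer with the pyranonyl group cis to the ketene undergoes 6π electrocyclisation onto the pyranone C–H carbon to give dienone 23, and enolisation, driven by aromatisation and the hydrogen bond to the C4 carbonyl, gives phenol 24. The closest known reaction type is the Danheiser benzannulation of alkenyl, aryl and heteroaryl α-diazo ketones with alkoxy- and siloxyalkynes; a 4-pyranone C=C bond has not been used as the vinyl partner, but it gives up far less aromatic stabilisation than the benzene and heteroarene rings that are known to react. Ring A of unit 1 is closed by a thermal disrotatory 6π electrocyclisation that forms C4a–C5 as the last bond of a six-membered ring. No stereocentre remains, the sp3 carbons of 21 and 23 being transient and racemic. The step needs OMe on C7 and OH on C5, which the polarity match of ketene and ynol ether secures, and closure at a single site, which is secured because the ketenyl-bearing pyranone carbon has only one neighbouring ring carbon, the C–H carbon that becomes C4a.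

Step 13
Reactants: 24 3-(benzyloxy)-5-hydroxy-7-methoxy-2-Ar-4H-chromen-4-one
Product: 25 2-{4-[4-(3,5-dihydroxy-7-methoxy-4-oxo-4H-chromen-2-yl)-2-hydroxyphenoxy]-3-methoxyphenyl}-3,5,7-trihydroxy-4H-chromen-4-one (target)
Conditions: H2 (1 atm), 10% Pd on carbon, THF/MeOH, 20 °C
Reagents that add atoms: none
Why: Catalytic hydrogenolysis should cleave all five O-benzyl ethers, while the aryl methyl ethers, the diaryl ether and the flavonol C2=C3 bonds are not reduced under these mild conditions.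

Compound list

1 | 2-(benzyloxy)-4-bromophenol | Oc1ccc(Br)cc1OCc1ccccc1 | starting material
2 | 4-fluoro-3-methoxybenzaldehyde | COc1cc(C=O)ccc1F | starting material
3 | 4-[2-(benzyloxy)-4-bromophenoxy]-3-methoxybenzaldehyde | COc1cc(C=O)ccc1Oc1ccc(Br)cc1OCc1ccccc1 | intermediate
4 | 1-[2,4-bis(benzyloxy)-6-hydroxyphenyl]ethanone | CC(=O)c1c(O)cc(OCc2ccccc2)cc1OCc1ccccc1 | starting material
5 | (E)-1-[2,4-bis(benzyloxy)-6-hydroxyphenyl]-3-{4-[2-(benzyloxy)-4-bromophenoxy]-3-methoxyphenyl}prop-2-en-1-one | COc1cc(/C=C/C(=O)c2c(O)cc(OCc3ccccc3)cc2OCc2ccccc2)ccc1Oc1ccc(Br)cc1OCc1ccccc1 | intermediate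
6 | trans-5,7-bis(benzyloxy)-2-{4-[2-(benzyloxy)-4-bromophenoxy]-3-methoxyphenyl}-3-hydroxychroman-4-one (racemic, one enantiomer drawn; formed in the flask) | COc1cc([C@@H]2[C@H](C(=O)c3c(OCc4ccccc4)cc(OCc4ccccc4)cc3O2)O)ccc1Oc1ccc(Br)cc1OCc1ccccc1 | intermediate
7 | 5,7-bis(benzyloxy)-2-{4-[2-(benzyloxy)-4-bromophenoxy]-3-methoxyphenyl}-3-hydroxy-4H-chromen-4-one | COc1cc(-c2oc3cc(OCc4ccccc4)cc(OCc4ccccc4)c3c(=O)c2O)ccc1Oc1ccc(Br)cc1OCc1ccccc1 | intermediate
8 | 3,5,7-tris(benzyloxy)-2-{4-[2-(benzyloxy)-4-bromophenoxy]-3-methoxyphenyl}-4H-chromen-4-one | COc1cc(-c2oc3cc(OCc4ccccc4)cc(OCc4ccccc4)c3c(=O)c2OCc2ccccc2)ccc1Oc1ccc(Br)cc1OCc1ccccc1 | intermediate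
9 | 3,5,7-tris(benzyloxy)-2-{4-[2-(benzyloxy)-4-(4,4,5,5-tetramethyl-1,3,2-dioxaborolan-2-yl)phenoxy]-3-methoxyphenyl}-4H-chromen-4-one | COc1cc(-c2oc3cc(OCc4ccccc4)cc(OCc4ccccc4)c3c(=O)c2OCc2ccccc2)ccc1Oc1ccc(B2OC(C)(C)C(C)(C)O2)cc1OCc1ccccc1 | intermediate
10 | kojic acid, 5-hydroxy-2-(hydroxymethyl)-4H-pyran-4-one | O=c1cc(CO)occ1O | starting material
11 | 6-bromo-5-hydroxy-2-(hydroxymethyl)-4H-pyran-4-one | O=c1cc(CO)oc(Br)c1O | intermediate
12 | 5-(benzyloxy)-6-bromo-2-(hydroxymethyl)-4H-pyran-4-one | O=c1cc(CO)oc(Br)c1OCc1ccccc1 | intermediate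
13 | 5-(benzyloxy)-6-bromo-4-oxo-4H-pyran-2-carboxylic acid | O=C(O)c1cc(=O)c(OCc2ccccc2)c(Br)o1 | intermediate
14 | 5-(benzyloxy)-6-[3-(benzyloxy)-4-{2-methoxy-4-[3,5,7-tris(benzyloxy)-4-oxo-4H-chromen-2-yl]phenoxy}phenyl]-4-oxo-4H-pyran-2-carboxylic acid | O=C(O)c1cc(=O)c(OCc2ccccc2)c(-c2ccc(Oc3ccc(-c4oc5cc(OCc6ccccc6)cc(OCc6ccccc6)c5c(=O)c4OCc4ccccc4)cc3OC)c(OCc3ccccc3)c2)o1 | intermediate
15 | 5-(benzyloxy)-6-[3-(benzyloxy)-4-{2-methoxy-4-[3,5,7-tris(benzyloxy)-4-oxo-4H-chromen-2-yl]phenoxy}phenyl]-4-oxo-4H-pyran-2-carbonyl chloride (formed in the flask) | O=C(Cl)c1cc(=O)c(OCc2ccccc2)c(-c2ccc(Oc3ccc(-c4oc5cc(OCc6ccccc6)cc(OCc6ccccc6)c5c(=O)c4OCc4ccccc4)cc3OC)c(OCc3ccccc3)c2)o1 | intermediate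
16 | 3,5,7-tris(benzyloxy)-2-[4-{2-(benzyloxy)-4-[3-(benzyloxy)-6-(diazoacetyl)-4-oxo-4H-pyran-2-yl]phenoxy}-3-methoxyphenyl]-4H-chromen-4-one (the 2-diazoacetyl-5-benzyloxy-6-aryl-4-pyranone) | [N-]=[N+]=CC(=O)c1cc(=O)c(OCc2ccccc2)c(-c2ccc(Oc3ccc(-c4oc5cc(OCc6ccccc6)cc(OCc6ccccc6)c5c(=O)c4OCc4ccccc4)cc3OC)c(OCc3ccccc3)c2)o1 | intermediate
17 | chloroacetaldehyde dimethyl acetal | COC(CCl)OC | starting material
18 | sodium methoxyacetylide NaC≡COMe (formed in the flask) | [Na+].[C-]#COC | intermediate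
19 | methoxyacetylene | COC#C | intermediate
20 | 3,5,7-tris(benzyloxy)-2-[4-{2-(benzyloxy)-4-[3-(benzyloxy)-4-oxo-6-(2-oxoethenyl)-4H-pyran-2-yl]phenoxy}-3-methoxyphenyl]-4H-chromen-4-one (pyranonylketene; formed in the flask) | O=C=Cc1cc(=O)c(OCc2ccccc2)c(-c2ccc(Oc3ccc(-c4oc5cc(OCc6ccccc6)cc(OCc6ccccc6)c5c(=O)c4OCc4ccccc4)cc3OC)c(OCc3ccccc3)c2)o1 | intermediate
21 | 3,5,7-tris(benzyloxy)-2-[4-{2-(benzyloxy)-4-[3-(benzyloxy)-6-(2-methoxy-4-oxocyclobut-2-en-1-yl)-4-oxo-4H-pyran-2-yl]phenoxy}-3-methoxyphenyl]-4H-chromen-4-one (racemic; formed in the flask) | COC1=CC(=O)C1c1cc(=O)c(OCc2ccccc2)c(-c2ccc(Oc3ccc(-c4oc5cc(OCc6ccccc6)cc(OCc6ccccc6)c5c(=O)c4OCc4ccccc4)cc3OC)c(OCc3ccccc3)c2)o1 | intermediate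
22 | 3,5,7-tris(benzyloxy)-2-[4-{2-(benzyloxy)-4-[3-(benzyloxy)-6-[(1E)-2-methoxy-4-oxobuta-1,3-dien-1-yl]-4-oxo-4H-pyran-2-yl]phenoxy}-3-methoxyphenyl]-4H-chromen-4-one (ketenyl group cis to the pyranonyl group; formed in the flask) | O=C=C/C(OC)=C\c1cc(=O)c(OCc2ccccc2)c(-c2ccc(Oc3ccc(-c4oc5cc(OCc6ccccc6)cc(OCc6ccccc6)c5c(=O)c4OCc4ccccc4)cc3OC)c(OCc3ccccc3)c2)o1 | intermediate
23 | 3-(benzyloxy)-2-[3-(benzyloxy)-4-{2-methoxy-4-[3,5,7-tris(benzyloxy)-4-oxo-4H-chromen-2-yl]phenoxy}phenyl]-7-methoxy-4aH-chromene-4,5-dione (racemic keto tautomer; formed in the flask) | COC1=CC(=O)C2C(=O)C(OCc3ccccc3)=C(c3ccc(Oc4ccc(-c5oc6cc(OCc7ccccc7)cc(OCc7ccccc7)c6c(=O)c5OCc5ccccc5)cc4OC)c(OCc4ccccc4)c3)OC2=C1 | intermediate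
24 | 3-(benzyloxy)-2-[3-(benzyloxy)-4-{2-methoxy-4-[3,5,7-tris(benzyloxy)-4-oxo-4H-chromen-2-yl]phenoxy}phenyl]-5-hydroxy-7-methoxy-4H-chromen-4-one | COc1cc(O)c2c(=O)c(OCc3ccccc3)c(-c3ccc(Oc4ccc(-c5oc6cc(OCc7ccccc7)cc(OCc7ccccc7)c6c(=O)c5OCc5ccccc5)cc4OC)c(OCc4ccccc4)c3)oc2c1 | intermediate
25 | 2-{4-[4-(3,5-dihydroxy-7-methoxy-4-oxo-4H-chromen-2-yl)-2-hydroxyphenoxy]-3-methoxyphenyl}-3,5,7-trihydroxy-4H-chromen-4-one | COc1cc(O)c2c(=O)c(O)c(-c3ccc(Oc4ccc(-c5oc6cc(O)cc(O)c6c(=O)c5O)cc4OC)c(O)c3)oc2c1 | target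

Step count and risk

Total step count: 13 (five to the unit 2 boronate, three to the bromopyranone acid, one for methoxyacetylene, four after convergence).
Longest linear sequence: 9 steps (steps 1, 2, 3, 4, 5, 9, 10, 12, 13).

Steps most likely to fail:

1. Step 12. The diazo ketone may lose nitrogen without migration, its diazo group may add as a dipole to the electron-rich alkyne, the ketene may dimerise before the cycloaddition, or the pyranone C–H carbon may be reluctant to enter the 6π closure. The fallback builds ring A of unit 1 by known flavonol chemistry and sets out from bromide 8. Palladium-catalysed formylation (Pd(OAc)2, di(1-adamantyl)butylphosphine, TMEDA, CO/H2, toluene, 100 °C) would give 3-(benzyloxy)-4-{2-methoxy-4-[3,5,7-tris(benzyloxy)-4-oxo-4H-chromen-2-yl]phenoxy}benzaldehyde F1. Commercial 1-(2,6-dihydroxy-4-methoxyphenyl)ethanone would be monobenzylated (BnBr, K2CO3, acetone) to 1-[2-(benzyloxy)-6-hydroxy-4-methoxyphenyl]ethanone F2. Claisen–Schmidt condensation of the two (KOH, EtOH/THF) would give (E)-1-[2-(benzyloxy)-6-hydroxy-4-methoxyphenyl]-3-Ar-prop-2-en-1-one F3, and Algar–Flynn–Oyamada oxidation (H2O2, NaOH) would give 5-(benzyloxy)-3-hydroxy-7-methoxy-2-Ar-4H-chromen-4-one F4. Hydrogenolysis of its five benzyl ethers (H2, Pd on carbon) comes back to the route at target 25.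

2. Step 3. The phenoxide may close on the α-carbon (5-exo) in place of the 6-endo closure, a diversion that a 6'-alkoxy group favours, and dehydrogenation of the dihydroflavonol may stall. The fallback separates ring closure from hydroxylation and sets out from chalcone 5. Oxidative cyclisation (catalytic I2, DMSO, 120 °C) would give 5,7-bis(benzyloxy)-2-{4-[2-(benzyloxy)-4-bromophenoxy]-3-methoxyphenyl}-4H-chromen-4-one F5. Dimethyldioxirane (acetone/CH2Cl2, 0 °C) would give its 2,3-epoxide F6, and catalytic TsOH would open this to the 3-hydroxyflavone, which is compound 7, where the route resumes at step 4.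

3. Step 9. Aqueous base may displace the activated C6 bromide before oxidative addition, and transmetalation may be slow with the carboxylate present. The fallback masks the acid and couples without water, setting out from acid 13. MeI and KHCO3 in DMF would give methyl 5-(benzyloxy)-6-bromo-4-oxo-4H-pyran-2-carboxylate F7. Coupling with boronate 9 (Pd(PPh3)4, CsF, 1,4-dioxane, 90 °C) would give methyl 5-(benzyloxy)-6-Ar-4-oxo-4H-pyran-2-carboxylate F8, and LiOH in THF/H2O at 0 °C would return to the route at acid 14.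

Further compounds

F1 | step 12 | 3-(benzyloxy)-4-{2-methoxy-4-[3,5,7-tris(benzyloxy)-4-oxo-4H-chromen-2-yl]phenoxy}benzaldehyde | COc1cc(-c2oc3cc(OCc4ccccc4)cc(OCc4ccccc4)c3c(=O)c2OCc2ccccc2)ccc1Oc1ccc(C=O)cc1OCc1ccccc1
F2 | step 12 | 1-[2-(benzyloxy)-6-hydroxy-4-methoxyphenyl]ethanone | CC(=O)c1c(O)cc(OC)cc1OCc1ccccc1
F3 | step 12 | (E)-1-[2-(benzyloxy)-6-hydroxy-4-methoxyphenyl]-3-[3-(benzyloxy)-4-{2-methoxy-4-[3,5,7-tris(benzyloxy)-4-oxo-4H-chromen-2-yl]phenoxy}phenyl]prop-2-en-1-one | COc1cc(O)c(C(=O)/C=C/c2ccc(Oc3ccc(-c4oc5cc(OCc6ccccc6)cc(OCc6ccccc6)c5c(=O)c4OCc4ccccc4)cc3OC)c(OCc3ccccc3)c2)c(OCc2ccccc2)c1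
F4 | step 12 | 5-(benzyloxy)-2-[3-(benzyloxy)-4-{2-methoxy-4-[3,5,7-tris(benzyloxy)-4-oxo-4H-chromen-2-yl]phenoxy}phenyl]-3-hydroxy-7-methoxy-4H-chromen-4-one | COc1cc(OCc2ccccc2)c2c(=O)c(O)c(-c3ccc(Oc4ccc(-c5oc6cc(OCc7ccccc7)cc(OCc7ccccc7)c6c(=O)c5OCc5ccccc5)cc4OC)c(OCc4ccccc4)c3)oc2c1
F5 | step 3 | 5,7-bis(benzyloxy)-2-{4-[2-(benzyloxy)-4-bromophenoxy]-3-methoxyphenyl}-4H-chromen-4-one | COc1cc(-c2cc(=O)c3c(OCc4ccccc4)cc(OCc4ccccc4)cc3o2)ccc1Oc1ccc(Br)cc1OCc1ccccc1
F6 | step 3 | 2,3-epoxide of F5, 5,7-bis(benzyloxy)-2-{4-[2-(benzyloxy)-4-bromophenoxy]-3-methoxyphenyl}-2,3-epoxychroman-4-one (racemic; the ring fusion can only be cis) | COc1cc(C23OC2C(=O)c2c(OCc4ccccc4)cc(OCc4ccccc4)cc2O3)ccc1Oc1ccc(Br)cc1OCc1ccccc1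
F7 | step 9 | methyl 5-(benzyloxy)-6-bromo-4-oxo-4H-pyran-2-carboxylate | COC(=O)c1cc(=O)c(OCc2ccccc2)c(Br)o1
F8 | step 9 | methyl 5-(benzyloxy)-6-[3-(benzyloxy)-4-{2-methoxy-4-[3,5,7-tris(benzyloxy)-4-oxo-4H-chromen-2-yl]phenoxy}phenyl]-4-oxo-4H-pyran-2-carboxylate | COC(=O)c1cc(=O)c(OCc2ccccc2)c(-c2ccc(Oc3ccc(-c4oc5cc(OCc6ccccc6)cc(OCc6ccccc6)c5c(=O)c4OCc4ccccc4)cc3OC)c(OCc3ccccc3)c2)o1
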